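**Retrosynthetic overview**
- The target is the cis-(2S,3R)-2,3-diaryl-1,4-benzodioxane dehydrodimer of piceatannol, and the last step is only a global desilylation.
- Key disconnection: both C–O bonds of the dioxane ring are cut at once. This is a [4+2] union of the o-quinone of one (E)-piceatannol unit (O=C–C=O) with the stilbene C=C of a second unit, the same oxidised catechol/olefin pairing presumed in the plant.
- The second unit is used as its Z isomer, so suprafacial addition gives the cis ring. A chiral titanium TADDOLate on the quinone sets the absolute sense.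
- Both partners come from piceatannol: the tetra-TBS ether followed by E→Z photoisomerisation, and the 3,5-bis-TBS ether followed by Ag2O. Piceatannol comes from cheap resveratrol by IBX ortho-hydroxylation.
- Ring order: only one ring, the 1,4-dioxane, is built (step 5). All arene rings are bought.

The sense of induction of the titanium TADDOLate in step 5 is not assigned in advance; whichever TADDOL enantiomer gives the (2S,3R) product is used.

Numbering note: unprimed stilbene positions belong to the resorcinol ring and primed positions to the catechol ring. TADDOL is trans-2,2-dimethyl-α,α,α',α'-tetraphenyl-1,3-dioxolane-4,5-dimethanol.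

**Step 1**
Reactants: 1 resveratrol ((E)-3,4',5-trihydroxystilbene)
Product: 3 piceatannol ((E)-3,3',4',5-tetrahydroxystilbene), via piceatannol o-quinone 2 (not isolated)
Conditions: IBX (1.1 equiv), MeOH, −25 °C, 1 h; then aq Na2S2O4, 0 °C
Reagents that add atoms: IBX (2-iodoxybenzoic acid), O=C1OI(=O)(O)c2ccccc12
Why: IBX ortho-oxygenation of a phenol (phenol-to-o-quinone oxidation) takes the para-vinyl-conjugated 4'-phenol to o-quinone 2, which dithionite reduces in the same pot to the catechol, and no stereocentre is made while the E-alkene is untouched.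

**Step 2**
Reactants: 3 piceatannol
Product: 4 (E)-3,3',4',5-tetrakis(tert-butyldimethylsilyloxy)stilbene
Conditions: TBSCl (5 equiv), imidazole (10 equiv), DMF, rt, 12 h, Ar
Reagents that add atoms: TBSCl (tert-butyldimethylsilyl chloride), CC(C)(C)[Si](C)(C)Cl
Why: Imidazole-promoted silyl ether formation caps all four phenols, which blocks redox exchange with the quinone partner later and prevents quinone methide formation, while the 4'-oxygen stays a good donor.

**Step 3**
Reactants: 4 (E)-3,3',4',5-tetrakis(tert-butyldimethylsilyloxy)stilbene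
Product: 5 (Z)-3,3',4',5-tetrakis(tert-butyldimethylsilyloxy)stilbene
Conditions: [Ru(bpy)3](PF6)2 (1 mol %), 450 nm LED, degassed MeCN/CH2Cl2, rt; chromatography to Z:E >99:1 (recovered 4 recycled)
Reagents that add atoms: none
Why: In this triplet energy-transfer E→Z photoisomerisation the low-energy ruthenium excited state sensitises the planar E-stilbene but not the twisted, higher-triplet Z isomer, so Z accumulates without 6π photocyclisation and the alkene geometry that becomes the cis relationship is set here.

**Step 4**
Reactants: 3 piceatannol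
Product: 8 (E)-3,5-bis(tert-butyldimethylsilyloxy)-3',4'-dihydroxystilbene, via catechol phenylboronate 6 (not isolated), via bis-silylated phenylboronate 7 (not isolated)
Conditions: PhB(OH)2 (1.05 equiv), 4 Å MS, THF/DMF, rt; then TBSCl (2.4 equiv), imidazole (5 equiv), rt; then pinacol (1.5 equiv), rt
Reagents that add atoms: TBSCl (tert-butyldimethylsilyl chloride), CC(C)(C)[Si](C)(C)Cl
Why: In this transient boronate protection only the ortho-diol can close a five-membered cyclic phenylboronate, so the two meta-related resorcinol OH groups alone are silylated, and transesterification to the more stable pinacol boronate then frees the catechol.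

**Step 5**
Reactants: 8 (E)-3,5-bis(tert-butyldimethylsilyloxy)-3',4'-dihydroxystilbene; 5 (Z)-3,3',4',5-tetrakis(tert-butyldimethylsilyloxy)stilbene
Product: 10 (2S,3R)-cis-hexa-TBS ether of the target, via silylated o-quinone 9 (not isolated)
Conditions: slow addition of 8 to Ag2O (4 equiv), Na2SO4, CH2Cl2, 0 °C, dark, cold filtration; then 5 (0.8 equiv), TiCl2(TADDOLate) (20 mol %, from TiCl2(OiPr)2 and the TADDOL enantiomer giving (2S,3R)-10), 4 Å MS, toluene/CH2Cl2, −78 to −40 °C, dark
Reagents that add atoms: none
Why: Proposed new method: Ag2O takes catechol 8 to o-quinone 9, the oxidised partner of the presumed biosynthesis, and its O=C–C=O unit adds across the electron-rich Z-alkene of 5 in an inverse-electron-demand hetero-Diels–Alder reaction that makes both C–O bonds on one alkene face, so the Z geometry is copied into the cis C2/C3 relationship; the alkene carbon next to the resorcinol ring is the nucleophilic end (positive charge builds next to the 4-silyloxyphenyl ring) and bonds to the quinone oxygen para to the styryl group, because the other carbonyl is vinylogously conjugated to the styryl donor, more basic, holds the tetravalent titanium and acts as the electron sink; chelation to TiCl2(TADDOLate) lowers the LUMO so that the reaction runs cold enough for ring closure to outrun C–C rotation, forces both aryl groups endo (away from the ligand) and lets the pseudo-axial ligand phenyl groups block one quinone face at the oxygen where the leading bond forms, so the choice of ligand enantiomer fixes (2S,3R); turnover is expected because 10 has no free OH and is a poor chelator; the closest known reaction types are the thermal o-quinone/styrene hetero-Diels–Alder synthesis of 1,4-benzodioxanes and the stereospecific quinone/styrene cycloadditions promoted by chiral titanium diolates.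

**Step 6**
Reactants: 10 (2S,3R)-cis-hexa-TBS ether of the target
Product: 11 target, (2S,3R)-3-(3,4-dihydroxyphenyl)-2-(3,5-dihydroxyphenyl)-6-[(E)-2-(3,5-dihydroxyphenyl)ethenyl]-2,3-dihydro-1,4-benzodioxine
Conditions: TBAF (6.6 equiv), AcOH (6.6 equiv), THF, 0 °C, Ar, dark; pH 5–6 work-up, Sephadex LH-20 (MeOH)
Reagents that add atoms: none
Why: Fluoride desilylation of aryl silyl ethers is buffered with acetic acid so that the 4-hydroxyphenyl group at C3 never sits as a phenoxide, which shuts off retro-oxa-Michael (quinone methide) opening and keeps the kinetic cis stereocentres and the E-alkene intact.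

**Compound list**
1 | resveratrol, (E)-3,4',5-trihydroxystilbene | Oc1ccc(/C=C/c2cc(O)cc(O)c2)cc1 | starting material
2 | piceatannol o-quinone, 4-[(E)-2-(3,5-dihydroxyphenyl)ethenyl]cyclohexa-3,5-diene-1,2-dione | Oc1cc(O)cc(/C=C/C2=CC(=O)C(=O)C=C2)c1 | intermediate
3 | piceatannol, (E)-3,3',4',5-tetrahydroxystilbene | Oc1cc(O)cc(/C=C/c2ccc(O)c(O)c2)c1 | intermediate
4 | (E)-3,3',4',5-tetrakis(tert-butyldimethylsilyloxy)stilbene | CC(C)(C)[Si](C)(C)Oc1cc(O[Si](C)(C)C(C)(C)C)cc(/C=C/c2ccc(O[Si](C)(C)C(C)(C)C)c(O[Si](C)(C)C(C)(C)C)c2)c1 | intermediate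
5 | (Z)-3,3',4',5-tetrakis(tert-butyldimethylsilyloxy)stilbene | CC(C)(C)[Si](C)(C)Oc1cc(O[Si](C)(C)C(C)(C)C)cc(/C=C\c2ccc(O[Si](C)(C)C(C)(C)C)c(O[Si](C)(C)C(C)(C)C)c2)c1 | intermediate
6 | piceatannol 3',4'-O-phenylboronate, 5-[(E)-2-(3,5-dihydroxyphenyl)ethenyl]-2-phenyl-1,3,2-benzodioxaborole | Oc1cc(O)cc(/C=C/c2ccc3OB(c4ccccc4)Oc3c2)c1 | intermediate
7 | 3,5-bis-TBS ether of boronate 6 | CC(C)(C)[Si](C)(C)Oc1cc(O[Si](C)(C)C(C)(C)C)cc(/C=C/c2ccc3OB(c4ccccc4)Oc3c2)c1 | intermediate
8 | (E)-3,5-bis(tert-butyldimethylsilyloxy)-3',4'-dihydroxystilbene | CC(C)(C)[Si](C)(C)Oc1cc(O[Si](C)(C)C(C)(C)C)cc(/C=C/c2ccc(O)c(O)c2)c1 | intermediate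
9 | 4-[(E)-2-[3,5-bis(tert-butyldimethylsilyloxy)phenyl]ethenyl]cyclohexa-3,5-diene-1,2-dione | CC(C)(C)[Si](C)(C)Oc1cc(O[Si](C)(C)C(C)(C)C)cc(/C=C/C2=CC(=O)C(=O)C=C2)c1 | intermediate
10 | (2S,3R)-cis-hexa-TBS ether of the target | CC(C)(C)[Si](C)(C)Oc1cc(O[Si](C)(C)C(C)(C)C)cc(/C=C/c2ccc3c(c2)O[C@H](c2ccc(O[Si](C)(C)C(C)(C)C)c(O[Si](C)(C)C(C)(C)C)c2)[C@H](c2cc(O[Si](C)(C)C(C)(C)C)cc(O[Si](C)(C)C(C)(C)C)c2)O3)c1 | intermediate
11 | (2S,3R)-3-(3,4-dihydroxyphenyl)-2-(3,5-dihydroxyphenyl)-6-[(E)-2-(3,5-dihydroxyphenyl)ethenyl]-2,3-dihydro-1,4-benzodioxine (cis) | Oc1cc(O)cc(/C=C/c2ccc3c(c2)O[C@H](c2ccc(O)c(O)c2)[C@H](c2cc(O)cc(O)c2)O3)c1 | target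

**Step count and risks**
Total step count: 6.
Longest linear sequence: 5 (steps 1, 2, 3, 5, 6).

**Step 5** is the most likely to fail. The dangers are low ee, Lewis-acid or electron-transfer induced Z→E leakage that gives the trans adduct, regioisomer formation, and C-alkylation of the quinone. The fallback gives up catalyst control and obtains the absolute configuration by resolution. Setting out from 9 and 5, the cycloaddition is run without any Lewis acid (toluene, 25–40 °C, dark). The less polar, more concerted pathway under these conditions best preserves the cis geometry. It gives 10 together with its mirror image, the (2R,3S)-cis-hexa-TBS adduct F1. The two are separated by preparative chiral SFC on an amylose tris(3,5-dimethylphenylcarbamate) phase, after any trans isomer or regioisomer has been removed on silica. The route is rejoined at 10.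

**Step 4** may fail in two ways: the boronate may not survive the silylation, or the free catechol 8 may dimerise during its later oxidation. The fallback avoids telling catechol from resorcinol altogether by installing the second catechol oxygen after silylation.
- Setting out from 1, acetylation of the 4'-OH with immobilised Candida antarctica lipase B and vinyl acetate gives 4'-O-acetylresveratrol F2.
- Silylation with TBSCl and imidazole gives 4'-O-acetyl-3,5-bis-O-TBS-resveratrol F3.
- Hydrazine hydrate at 0 °C removes the aryl acetate and gives 3,5-bis-O-TBS-resveratrol F4.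
- IBX (DMF, rt) oxidises this monophenol directly to the o-quinone, and the route is rejoined at 9. Compound 8 and Ag2O are bypassed, and no catechol is present that could couple with the quinone.

**Step 6** may suffer epimerisation at C3 to the trans isomer, or air oxidation while six phenols are set free. The fallback never lets a phenoxide exist. Setting out from 10, CsF and Ac2O in MeCN turn each aryl silyl ether directly into an aryl acetate. This gives the stable, silica-purifiable hexaacetate of the target F5. Hydrazine acetate in THF/MeOH at 0 °C then removes the acetates close to neutral pH, and the route is rejoined at 11.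

**Further compounds**
F1 | step 5 | (2R,3S)-cis-hexa-TBS adduct, mirror image of 10 | CC(C)(C)[Si](C)(C)Oc1cc(O[Si](C)(C)C(C)(C)C)cc(/C=C/c2ccc3c(c2)O[C@@H](c2ccc(O[Si](C)(C)C(C)(C)C)c(O[Si](C)(C)C(C)(C)C)c2)[C@@H](c2cc(O[Si](C)(C)C(C)(C)C)cc(O[Si](C)(C)C(C)(C)C)c2)O3)c1
F2 | step 4 | 4'-O-acetylresveratrol | CC(=O)Oc1ccc(/C=C/c2cc(O)cc(O)c2)cc1
F3 | step 4 | 4'-O-acetyl-3,5-bis-O-TBS-resveratrol | CC(=O)Oc1ccc(/C=C/c2cc(O[Si](C)(C)C(C)(C)C)cc(O[Si](C)(C)C(C)(C)C)c2)cc1
F4 | step 4 | 3,5-bis-O-TBS-resveratrol | Oc1ccc(/C=C/c2cc(O[Si](C)(C)C(C)(C)C)cc(O[Si](C)(C)C(C)(C)C)c2)cc1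
F5 | step 6 | (2S,3R)-cis-hexaacetate of the target | CC(=O)Oc1cc(OC(C)=O)cc(/C=C/c2ccc3c(c2)O[C@H](c2ccc(OC(C)=O)c(OC(C)=O)c2)[C@H](c2cc(OC(C)=O)cc(OC(C)=O)c2)O3)c1
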